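The leftover Z was where I began: X stood at 0.600 equiv to Z, and each X takes one Z, so X was the limiting reagent and could turn 0.600 of the Z charge at most.

| setting | south | south-east | ochre | red |
|---|---|---|---|---|
| Z | 0.40 M | 1.6 M | 0.80 M | 0.80 M |
| X | 0.60 equiv | 0.60 equiv | 0.600 equiv | 0.600 equiv |
| temperature | −2 °C | 14 °C |  |  |
| remark | run made earlier | run made earlier | at 20 °C until 30 min, from then on at −10 °C | at 20 °C throughout |
| time |  |  | 2.5 h | 1.2 h |

south run (percent of the Z charged): time / h: D / % = 0.500: 6; 1.00: 11; 2.50: 13; 6.00: 18

south-east run (percent of the Z charged): time / min: D / % = 10.0: 19; 20.0: 23; 50.0: 24; 120: 26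

(standard deviation of a reading: 1.5 percentage points)

1. which one finishes higher in amount of D, in percent of the Z charged ("neither" within 2 percentage points) (ochre / red / neither)
2. amount of D at the end, in percent of the Z charged, ochre
3. amount of D at the end, in percent of the Z charged, red

- in percentages every species weighs as the Z in it: one G counts as two
- what was read earlier has a scatter of 1.5 percentage points, one standard deviation
- steps that have been proposed: Z + X -> D; Z + X -> J; 2 Z -> G

My bench rule was a budget: each X spent writes one D or one J, so D at the end is the X spent times the D made per X. The last south-east reading, 26% at 0.60 equiv, read with its X taken as spent, gave 0.433 as this D share, the selectivity in its plainest form. The last south reading, at −2 °C, gave 0.300, less than the warmer run, but D in the south run was still rising between its last two readings, from 13% to 18%, so I held this figure as a rough reading of the colder share. Taking the south-east share for both flasks, I budgeted 26.0% of the Z charge.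

I took the rule as it stands for red, held at 20 °C throughout. Ochre is the other end: X unspent at the change of temperature goes on at the colder share or stays unspent. If it stayed unspent, the difference would reach the margin once that unspent fraction of X passed the margin over the budget, 7.69%. Since the equivalents match and both proposed X steps are second order, time multiplied by Z charge compares flasks at one temperature: ochre's 30 min at 0.80 M equals 15.0 min at 1.6 M, though ochre was warmer than the south-east run. South-east at 20.0 min still had 11.5% of its budget unwritten, a reading above the border. If all of that reacted cold, it would cost 0.92 percentage points; if none did, 3 points. I expected the first and committed to no winner.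

The forecast gave 26% for ochre and 27.5% for red, hence neither, “though this is borderline”. Its red stood above my budget.

Ochre gave 25.7% and red 26.5%, so the answer is neither, with a gap of 0.80 points against the margin of 2 points. At the change of temperature, after 0.500 h, ochre held 3.90% of its own charge of X, under my border of 7.69%. Red ended with 0.15% of its X, and the share 0.433 on the X spent gives 25.9%.

    Z + X → D (k = 6.80 M⁻¹ h⁻¹, Ea = 71.0 kJ mol⁻¹)
    Z + X → J (k = 8.60 M⁻¹ h⁻¹, Ea = 57.0 kJ mol⁻¹)
    2 Z → G (k = 0.100 M⁻¹ h⁻¹, Ea = 59.0 kJ mol⁻¹)
    (constants at 20 °C)

A neighbouring flask is ochre with 0.240 equiv of X, and the share 0.433 budgets 10.4% of the Z charge for D. The computed flask gave 10.5%, with 0.32% of its X left.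

Readings and results come from a simulation for an exercise, and the scatter is random.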